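**Strategy.** The cyclohexene ring (C1 quaternary, C2 benzylic stereocentre, C3=C4, C5H2, C6H2) is cut at C1–C2 and C5–C6. C1 is C4 of curcumin and carries two identical feruloyl groups, so it is no stereocentre, and C2–C5 form a 1-arylbutadiene. A copper(II)–bis(oxazoline)-catalysed Diels–Alder reaction of (E)-1-(3,4-dimethoxyphenyl)buta-1,3-diene with a 4-methylenecurcumin makes both ring bonds, the C3=C4 alkene and the (2R) centre in one operation. The precursor is an acyclic, bench-stable, O-silylated 4-(tosylmethyl)curcumin that releases the chelating 2-methylene-1,3-dione in the flask; C6 comes from formaldehyde.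

Key step: step 4

Assumption: curcumin derivatives are written as diketo tautomers although they exist largely as enols. The sense of induction of the copper catalyst on this dienophile, which lies on the C2 axis of the complex, cannot be read from a simple model; both enantiomers of the ligand are commercial, and the route is written for the one that gives the (2R) centre in a pilot run.

**Step 1**
Reactants: 1 (E)-3,4-dimethoxycinnamaldehyde
Product: 2 (E)-1-(3,4-dimethoxyphenyl)buta-1,3-diene
Conditions: Ph3PCH3Br, KOtBu, THF, 0 °C → rt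
Reagents that add atoms: methyltriphenylphosphonium bromide, C[P+](c1ccccc1)(c1ccccc1)c1ccccc1.[Br-]
Why: Wittig methylenation with the non-stabilised ylide should attack only the aldehyde and leave the existing (E)-alkene untouched, so the (E)-diene should form with no stereochemical issue at the new terminal C=C.

**Step 2**
Reactants: 3 curcumin
Product: 4 di-O-TBS-curcumin, (1E,6E)-1,7-bis[4-(tert-butyldimethylsilyloxy)-3-methoxyphenyl]hepta-1,6-diene-3,5-dione
Conditions: TBSCl, imidazole, DMF, 0 °C → rt; aq. NH4Cl work-up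
Reagents that add atoms: tert-butyldimethylsilyl chloride, CC(C)(C)[Si](C)(C)Cl
Why: Imidazole-mediated silylation of the two phenols is expected (any silyl enol ether at the diketone should hydrolyse on work-up), and the aryl silyl ethers prevent phenol oxa-Michael addition and copper phenoxide formation in the later steps.

**Step 3**
Reactants: 4 di-O-TBS-curcumin
Product: 5 (1E,6E)-1,7-bis[4-(tert-butyldimethylsilyloxy)-3-methoxyphenyl]-4-[(4-methylphenyl)sulfonylmethyl]hepta-1,6-diene-3,5-dione
Conditions: 37% aq. CH2O, TolSO2Na, HCO2H, THF–H2O, rt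
Reagents that add atoms: formaldehyde, C=O; sodium p-toluenesulfinate, Cc1ccc(cc1)S(=O)[O-].[Na+]
Why: In this three-component Mannich-type sulfonylmethylation, Knoevenagel condensation of the acidic 1,3-diketone with formaldehyde is followed by sulfa-Michael addition of the sulfinate, which should trap the reactive methylene dione as a storable sulfone.

**Step 4**
Reactants: 5 4-(tosylmethyl) dione; 2 (E)-1-(3,4-dimethoxyphenyl)buta-1,3-diene
Product: 7 (2E,2'E)-1,1'-[(2R)-2-(3,4-dimethoxyphenyl)cyclohex-3-ene-1,1-diyl]bis{3-[4-(tert-butyldimethylsilyloxy)-3-methoxyphenyl]prop-2-en-1-one}, via (1E,6E)-1,7-bis[4-(tert-butyldimethylsilyloxy)-3-methoxyphenyl]-4-methylidenehepta-1,6-diene-3,5-dione 6 (not isolated)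
Conditions: (i) K2CO3 (powdered, anhydrous), CH2Cl2, 0 °C, then cold filtration under argon; (ii) 2 (2 equiv), [Cu(t-Bu-box)](SbF6)2 (10 mol %, whichever enantiomer gives the (2R)-adduct), CH2Cl2, −40 → −20 °C
Reagents that add atoms: none
Why: K2CO3 removes the acidic C4–H of 5 and the enolate expels p-toluenesulfinate (E1cB) to give the 2-methylene-1,3-dione 6, whose two carbonyl oxygens chelate the cationic copper(II)–bis(oxazoline) and lower the LUMO of the exocyclic C=CH2. The ring should then form by a concerted, asynchronous normal-electron-demand Diels–Alder reaction; the closest known types are the Cu(II)–box-catalysed enantioselective Diels–Alder reaction of chelating 2-alkylidene-1,3-dicarbonyl dienophiles and the racemic Knoevenagel/Diels–Alder domino of 1,3-diketones with formaldehyde and dienes. The cyclohexene closes by intermolecular [4+2] cycloaddition, suprafacial on both partners: the unsubstituted diene terminus bonds to the exocyclic CH2 (C5–C6) and the aryl-bearing terminus to the central carbon (C1–C2), which is the "ortho" orientation set by the largest HOMO coefficient of the diene and the largest LUMO coefficient of the dienophile. The C2 axis of the chelate runs through Cu, C1 and the CH2 carbon, so the two faces of the dienophile are homotopic and the only stereochemical variable is whether the diene body lies over one acyl arm or the other; the tert-butyl groups of the ligand fill two diagonal quadrants, make these two orientations diastereomeric and so control the single new stereocentre C2, intended as (R). The step needs chemoselectivity for the 1,1-diacyl C=CH2 over the two cinnamoyl C=C bonds, secured by its double activation and unsubstituted terminus, and periselectivity for the C=C over the oxadiene mode; a 2-styryl-dihydropyran from hetero-Diels–Alder addition could still reach constitutionally the same cyclohexene by Claisen rearrangement.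

**Step 5**
Reactants: 7 bis-TBS ether of the target
Product: 8 CNP0213153.1, (2E,2'E)-1,1'-[(2R)-2-(3,4-dimethoxyphenyl)cyclohex-3-ene-1,1-diyl]bis[3-(4-hydroxy-3-methoxyphenyl)prop-2-en-1-one]
Conditions: HF·pyridine, pyridine, THF, 0 °C → rt
Reagents that add atoms: none
Why: Fluoride cleavage of the aryl silyl ethers under weakly acidic, non-basic conditions should spare the retro-Claisen-prone non-enolisable 1,3-diketone, and C2 carries no acidic hydrogen and should keep its configuration.

**Compound list**
1 | (E)-3,4-dimethoxycinnamaldehyde | O=C/C=C/c1ccc(OC)c(OC)c1 | starting material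
2 | (E)-1-(3,4-dimethoxyphenyl)buta-1,3-diene | C=C/C=C/c1ccc(OC)c(OC)c1 | intermediate
3 | curcumin, (1E,6E)-1,7-bis(4-hydroxy-3-methoxyphenyl)hepta-1,6-diene-3,5-dione | COc1cc(/C=C/C(=O)CC(=O)/C=C/c2ccc(O)c(OC)c2)ccc1O | starting material
4 | di-O-TBS-curcumin | COc1cc(/C=C/C(=O)CC(=O)/C=C/c2ccc(O[Si](C)(C)C(C)(C)C)c(OC)c2)ccc1O[Si](C)(C)C(C)(C)C | intermediate
5 | 4-(tosylmethyl)-di-O-TBS-curcumin | COc1cc(/C=C/C(=O)C(CS(=O)(=O)c2ccc(C)cc2)C(=O)/C=C/c2ccc(O[Si](C)(C)C(C)(C)C)c(OC)c2)ccc1O[Si](C)(C)C(C)(C)C | intermediate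
6 | 4-methylidene-di-O-TBS-curcumin (formed in the flask) | COc1cc(/C=C/C(=O)C(=C)C(=O)/C=C/c2ccc(O[Si](C)(C)C(C)(C)C)c(OC)c2)ccc1O[Si](C)(C)C(C)(C)C | intermediate
7 | (2R)-cyclohexene adduct, bis-TBS ether of the target | COc1cc(/C=C/C(=O)C2(C(=O)/C=C/c3ccc(O[Si](C)(C)C(C)(C)C)c(OC)c3)CCC=C[C@@H]2c2ccc(OC)c(OC)c2)ccc1O[Si](C)(C)C(C)(C)C | intermediate
8 | CNP0213153.1, (2R) | COc1cc(/C=C/C(=O)C2(C(=O)/C=C/c3ccc(O)c(OC)c3)CCC=C[C@@H]2c2ccc(OC)c(OC)c2)ccc1O | target

**Total step count:** 5. **Longest linear sequence:** 4 steps (3 → 4 → 5 → 7 → 8).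

**Steps most likely to fail**

1. Step 4. The catalyst may discriminate poorly between the two diene orientations, because the reacting C=CH2 lies on the C2 axis far from the ligand. The free methylene dione may also dimerise by hetero-Diels–Alder addition, and the electron-rich diene may oligomerise. Fallback: the stereocentre is set by iridium-catalysed allylic alkylation and the ring is closed by metathesis. It sets out from 1 and 4 and comes back at 7. Luche reduction of 1 (NaBH4, CeCl3, MeOH) would give (E)-3-(3,4-dimethoxyphenyl)prop-2-en-1-ol F1, and ClCO2Me/pyridine would give (E)-3-(3,4-dimethoxyphenyl)allyl methyl carbonate F2. Branched-selective allylation of 4 with F2 ([Ir(cod)Cl]2, a Feringa-type phosphoramidite of the appropriate hand, THF) should give the (S)-1-arylallyl dione F3. Michael addition of F3 to acrolein (cat. Et3N) would give the quaternary aldehyde F4, Wittig methylenation the diene F5, and ring-closing metathesis (Grubbs II, CH2Cl2, 40 °C) closes the cyclohexene to 7.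

2. Step 3. The transient methylene dione may be intercepted by a second molecule of 4 instead of by sulfinate (bis-adduct), or sulfinate may be lost again during purification. Fallback: a Mannich/Cope-elimination route that sets out from 4 and comes back at 6. Dimethylmethyleneiminium iodide (CH2Cl2, rt) would give the 4-(dimethylaminomethyl) dione F6. mCPBA at −20 °C would give the N-oxide F7, which should undergo Cope elimination in the flask to 6; after a cold bicarbonate wash and drying the solution enters part (ii) of step 4.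

3. Step 5. Fluoride or adventitious base may trigger retro-Claisen C–C cleavage of the non-enolisable 1,3-diketone, or desilylation may stop halfway. Fallback: acid-labile acetal protection carried from the start, setting out from 3 and coming back at 8. MOMCl/iPr2NEt would give di-O-MOM-curcumin F8. Steps 3 and 4 as written would give the sulfone F9, the methylene dione F10 (in the flask) and the (2R)-adduct F11. HCl in MeOH at rt should then release 8.

**Further compounds**
F1 | step 4 | (E)-3-(3,4-dimethoxyphenyl)prop-2-en-1-ol | OC/C=C/c1ccc(OC)c(OC)c1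
F2 | step 4 | (E)-3-(3,4-dimethoxyphenyl)allyl methyl carbonate | COC(=O)OC/C=C/c1ccc(OC)c(OC)c1
F3 | step 4 | (1E,6E)-1,7-bis[4-(tert-butyldimethylsilyloxy)-3-methoxyphenyl]-4-[(1S)-1-(3,4-dimethoxyphenyl)prop-2-en-1-yl]hepta-1,6-diene-3,5-dione | C=C[C@@H](C(C(=O)/C=C/c1ccc(O[Si](C)(C)C(C)(C)C)c(OC)c1)C(=O)/C=C/c1ccc(O[Si](C)(C)C(C)(C)C)c(OC)c1)c1ccc(OC)c(OC)c1
F4 | step 4 | 4-[(1R)-1-(3,4-dimethoxyphenyl)prop-2-en-1-yl]-4-(3-oxopropyl) analogue of 4 | C=C[C@@H](C(CCC=O)(C(=O)/C=C/c1ccc(O[Si](C)(C)C(C)(C)C)c(OC)c1)C(=O)/C=C/c1ccc(O[Si](C)(C)C(C)(C)C)c(OC)c1)c1ccc(OC)c(OC)c1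
F5 | step 4 | 4-(but-3-en-1-yl)-4-[(1R)-1-(3,4-dimethoxyphenyl)prop-2-en-1-yl] analogue of 4 | C=C[C@@H](C(CCC=C)(C(=O)/C=C/c1ccc(O[Si](C)(C)C(C)(C)C)c(OC)c1)C(=O)/C=C/c1ccc(O[Si](C)(C)C(C)(C)C)c(OC)c1)c1ccc(OC)c(OC)c1
F6 | step 3 | 4-(dimethylaminomethyl)-di-O-TBS-curcumin | COc1cc(/C=C/C(=O)C(CN(C)C)C(=O)/C=C/c2ccc(O[Si](C)(C)C(C)(C)C)c(OC)c2)ccc1O[Si](C)(C)C(C)(C)C
F7 | step 3 | N-oxide of F6 | COc1cc(/C=C/C(=O)C(C[N+](C)(C)[O-])C(=O)/C=C/c2ccc(O[Si](C)(C)C(C)(C)C)c(OC)c2)ccc1O[Si](C)(C)C(C)(C)C
F8 | step 5 | di-O-MOM-curcumin | COCOc1ccc(/C=C/C(=O)CC(=O)/C=C/c2ccc(OCOC)c(OC)c2)cc1OC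
F9 | step 5 | 4-(tosylmethyl)-di-O-MOM-curcumin | COCOc1ccc(/C=C/C(=O)C(CS(=O)(=O)c2ccc(C)cc2)C(=O)/C=C/c2ccc(OCOC)c(OC)c2)cc1OC
F10 | step 5 | 4-methylidene-di-O-MOM-curcumin | COCOc1ccc(/C=C/C(=O)C(=C)C(=O)/C=C/c2ccc(OCOC)c(OC)c2)cc1OC
F11 | step 5 | (2R)-cyclohexene adduct, bis-MOM ether of the target | COCOc1ccc(/C=C/C(=O)C2(C(=O)/C=C/c3ccc(OCOC)c(OC)c3)CCC=C[C@@H]2c2ccc(OC)c(OC)c2)cc1OC
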